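The meeting opened on one number, 28.3 %, which the analyst called the leak: the share of the starting material lost that has not arrived as target.

common to all: free catalyst 0.77 mol%
- Wednesday's: starting material 69 mM; second substrate 0.50 equiv; reagent 0.60 equiv; run made earlier
- Monday's: starting material 46 mM; second substrate 0.25 equiv; reagent 0.60 equiv; run made earlier
- autumn: starting material 46 mM; second substrate 0.500 equiv; reagent 0.600 equiv; time 2.0 h
- dawn: starting material 46 mM; second substrate 0.500 equiv; reagent 0.800 equiv; time 2.0 h
- noon: starting material 46 mM; second substrate 0.500 equiv; reagent 1.20 equiv; time 2.0 h
- midnight: starting material 46 mM; second substrate 0.500 equiv; reagent 2.00 equiv; time 2.0 h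
- winter: starting material 46 mM; second substrate 0.500 equiv; reagent 3.00 equiv; time 2.0 h

| run | time / min | target / % | starting material / % |
|---|---|---|---|
| Wednesday's | 3.00 | 5 | 90 |
| Wednesday's | 6.00 | 9 | 86 |
| Wednesday's | 10.0 | 16 | 77 |
| Wednesday's | 15.0 | 23 | 68 |
| Wednesday's | 20.0 | 30 | 61 |
| Wednesday's | 25.0 | 33 | 56 |
| Monday's | 2.00 | 5 | 96 |
| Monday's | 3.00 | 3 | 95 |
| Monday's | 4.00 | 8 | 89 |
| Monday's | 6.00 | 8 | 85 |
| Monday's | 10.0 | 15 | 75 |
| Monday's | 15.0 | 20 | 67 |
| Monday's | 25.0 | 33 | 52 |

(each reading ± 2 percentage points)

- "hardly changes" means that all values lie within two and a half points (for a concentration: within two and a half percent of the largest)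

* amount of target at the end, in percent of the starting material charged for autumn, dawn, noon, midnight, winter, in this order
* how that number moves from the first to the last of them (hardly changes / falls all the way / falls, then rises / rises all the way / rises, then falls)

The analyst explained how the leak was read. She pooled the last reading of each earlier run, each carrying a scatter of 2 percentage points. Wednesday's run showed 33 % target with 56 % starting material left at 25.0 min, and Monday's run showed 33 % target with 52 % left at 25.0 min.

The bench chemist then pointed out that Monday's target had reached 33 %, more than the 0.25 equiv of second substrate charged, so second substrate is not spent one for one on target.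

The chair turned to reagent, which stood at 0.60 equiv in both runs and so had never been varied. He proposed, as an assumption, that each starting material lost costs one reagent, whichever way it goes. The leak then becomes a correction to the reagent charge: on that assumption, in a flask short of reagent, the limiting reagent, the target at the end is the reagent charge with the leak's share taken off it.

Time did not seem to stand in the way, the bench chemist added, since Monday's run had lost 48.0 % of its starting material by 25.0 min, and the new flasks run for 2.0 h.

My own reckoning in these minutes follows the chair. Autumn, with 0.600 equiv, should give 43.0 % target, and dawn, with 0.800 equiv, should give 57.4 %. For noon, midnight and winter I commit to no figure: both runs behind the leak stood at 0.60 equiv of reagent.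

The forecast, made from the same two runs, gives 43 %, 57 %, 67 %, 68 % and 68 %, says the number rises all the way, and holds that “With 1.2 equiv or more, starting material limits”.

The flasks give 46.0 %, 57.7 %, 69.1 %, 75.0 % and 77.0 %, so the number rises all the way.

    starting material + free catalyst ⇌ catalyst intermediate A (K = 2300 L mol⁻¹, k = 1.50 L mol⁻¹ s⁻¹)
    reagent + catalyst intermediate A → free catalyst + target (k = 6.20 L mol⁻¹ s⁻¹)
    second substrate + free catalyst ⇌ catalyst intermediate B (K = 110 L mol⁻¹, k = 1.50 L mol⁻¹ s⁻¹)
    reagent + catalyst intermediate B → free catalyst + second product (k = 1.10 L mol⁻¹ s⁻¹)
    starting material ⇌ dormant form (K = 16.0, k = 1.30 × 10⁻⁴ s⁻¹)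

In autumn at 2.00 h, reagent stands at 0.0394 % of its charge, the first to run out, and second product stands at 6.42 mM, which is 23.3 % of the reagent charged. Put to dawn, the leak of 28.3 % gives 57.4 % against the 57.7 % found, with 0.78 % of the reagent left. Dawn's second product stands at 9.97 mM, which is 27.1 % of the reagent charged.

The readings are calculated on assumed constants.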